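**Retrosynthetic overview**

- Feature: in the 1,2-dioxane (O1–O2–C3–C4–C5–C6) both peroxide carbons lie β to a carbonyl-level carbon. C3 is β to the ester carbonyl through the exocyclic CH2, and C6 is β to side-chain C2' (the methyl-bearing diene carbon, a latent ketone) through C1'. The O1–O2 unit is therefore H2O2 added in conjugate fashion twice.
- The diene is made last: C2'=C3' by Horner–Wadsworth–Emmons olefination of the C2' methyl ketone with an allylic phosphonate obtained from allylbenzene by cross-metathesis.
- The only ring formed, the 1,2-dioxane, arises in one operation from an acyclic keto dienoate and H2O2: C6–O2 by amine-catalysed asymmetric hydroperoxidation of the enone, then C3–O1 by 6-exo peroxy-Michael closure onto the enoate.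
- The keto dienoate comes from methyl (R)-3-hydroxy-2-methylpropanoate (C4 stereocentre bought): iodide, Negishi coupling of the derived alkylzinc with (E)-4-iodopent-3-en-2-one, reduction, double oxidation and aldehyde-selective Wittig olefination.

Key step: step 7

Assumption: the quinine-derived primary amine is taken to deliver H2O2 to the C6 Re face of the (6E)-enone by analogy with β-monosubstituted enones; should the sense prove opposite, the quinidine-derived pseudoenantiomer is used under otherwise identical conditions.

**Step 1**
Reactants: 1 methyl (2R)-3-hydroxy-2-methylpropanoate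
Product: 2 methyl (2S)-3-iodo-2-methylpropanoate
Conditions: PPh3, imidazole, I2, CH2Cl2, 0 °C to rt
Reagents that add atoms: iodine, [I][I]
Why: Appel-type iodination converts the primary alcohol to the iodide by SN2 displacement at CH2, so the α-stereocentre is untouched and its descriptor changes from R to S only through the priority change.

**Step 2**
Reactants: 3 pentane-2,4-dione
Product: 4 (3E)-4-iodopent-3-en-2-one
Conditions: PPh3, I2, Et3N, MeCN, 0 °C to rt; chromatographic separation of the E isomer (geometry checked by NOE)
Reagents that add atoms: iodine, [I][I]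
Why: Deoxygenative iodination of the β-diketone enol by Ph3P·I2 (O-phosphonium formation, then iodide addition–elimination) should give the β-iodo enone, and iodide-mediated equilibration is expected to favour the E isomer, in which the C–I and C=O dipoles oppose, which is separated from any Z isomer before use.

**Step 3**
Reactants: 2 methyl (2S)-3-iodo-2-methylpropanoate; 4 (3E)-4-iodopent-3-en-2-one
Product: 6 methyl (2R,4E)-2,4-dimethyl-6-oxohept-4-enoate, via alkylzinc iodide 5 (not isolated)
Conditions: Zn, LiCl, THF, 30 °C (Zn activated with BrCH2CH2Br, Me3SiCl); then 4, Pd(PPh3)4 (3 mol%), THF, rt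
Reagents that add atoms: none
Why: Zinc insertion into the primary C–I bond gives a β-zincio ester whose stereocentre is not the metallated carbon, and Negishi cross-coupling with the (E)-vinyl iodide under zerovalent palladium should proceed with retention of alkene geometry while the soft organozinc leaves ester and ketone alone.

**Step 4**
Reactants: 6 methyl (2R,4E)-2,4-dimethyl-6-oxohept-4-enoate
Product: 7 (2R,4E)-2,4-dimethylhept-4-ene-1,6-diol (mixture of C6 carbinol epimers)
Conditions: iBu2AlH (4.5 equiv), CH2Cl2, −78 to 0 °C; aq. potassium sodium tartrate work-up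
Reagents that add atoms: none
Why: Hydride reduction with iBu2AlH takes the ester to the primary alcohol and adds 1,2 to the enone, leaving the trisubstituted alkene and C2 intact, while the new carbinol centre forms unselectively and is erased in step 5.

**Step 5**
Reactants: 7 (2R,4E)-2,4-dimethylhept-4-ene-1,6-diol
Product: 8 (2R,4E)-2,4-dimethyl-6-oxohept-4-enal
Conditions: Dess–Martin periodinane (2.6 equiv), NaHCO3, CH2Cl2, 0 °C to rt; crude product used directly
Reagents that add atoms: none
Why: Dess–Martin oxidation converts the primary and the allylic secondary alcohol in one operation under bicarbonate buffering, which is mild enough to keep the α-methyl aldehyde configurationally intact when it is not chromatographed.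

**Step 6**
Reactants: 8 (2R,4E)-2,4-dimethyl-6-oxohept-4-enal; 9 methyl 2-(triphenyl-λ5-phosphanylidene)acetate
Product: 10 methyl (2E,4R,6E)-4,6-dimethyl-8-oxonona-2,6-dienoate
Conditions: 9 (1.2 equiv), CH2Cl2, rt
Reagents that add atoms: none
Why: Wittig olefination with a stabilised ylide reacts only at the aldehyde (the hindered conjugated ketone is inert at room temperature) and should give the (E)-enoate without added base, so C4 is not epimerised.

**Step 7**
Reactants: 10 methyl (2E,4R,6E)-4,6-dimethyl-8-oxonona-2,6-dienoate; 11 hydrogen peroxide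
Product: 14 methyl 2-[(3S,4R,6R)-4,6-dimethyl-6-(2-oxopropyl)-1,2-dioxan-3-yl]acetate, via hydroperoxy ketone 12 (not isolated), via peroxyhemiketal 13 (not isolated)
Conditions: 9-amino-9-deoxy-epi-quinine (10 mol%), CF3CO2H (20 mol%), 50% aq. H2O2 (3 equiv), 1,4-dioxane, 30 °C; filtration through silica; then Et3N (0.3 equiv), CF3CH2OH, 0 °C to rt
Reagents that add atoms: none
Why: Proposed new method: the primary amine condenses with the methyl ketone of 10 to a chiral iminium ion whose protonated quinuclidine steers H2O2 by hydrogen bonding to the Re face of C6 (C6–O2 bond, 6R, catalyst control; the remote C4 centre adds little bias), and hydrolysis releases hydroperoxy ketone 12, which rests reversibly as the five-membered peroxyhemiketal 13. The closest known reaction types are the cinchona-primary-amine-catalysed hydroperoxidation of β-monosubstituted enones with H2O2 and the amine/fluoroalcohol-mediated intramolecular peroxy-Michael closure of hydroperoxy enoates to 1,2-dioxanes; forming a tetrasubstituted C–OO centre on a β,β-disubstituted enone and coupling it to that closure is not established. With Et3N in CF3CH2OH, 13 reopens to 12 and the hydroperoxide adds to C3 of the (E)-enoate in a 6-exo-trig closure (C3–O1 bond) that forms the 1,2-dioxane. C3 (S) is set by substrate control: the chair transition state carries the C4 methyl, the C6 oxopropyl arm and the incipient CH2CO2Me equatorial (C6 methyl axial), which gives the 3,4-trans ring, and the reversibility of the peroxy-Michael step under base lets any 3,4-cis isomer drain to this all-equatorial product. The step needs face selectivity at C6, secured by the chiral iminium ion acting on a geometrically pure (6E)-enone, and hydroperoxide-over-epoxide chemoselectivity, secured by the mild temperature of the first stage, by removing the primary amine before base is added and by a tertiary amine in a protic fluoroalcohol that protonates enolates before they can displace the O–O bond.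

**Step 8**
Reactants: 15 allylbenzene; 16 diethyl allylphosphonate
Product: 17 diethyl [(2E)-4-phenylbut-2-en-1-yl]phosphonate
Conditions: 15 (3 equiv), second-generation Grubbs catalyst RuCl2(=CHPh)(H2IMes)(PCy3) (3 mol%), 1,4-benzoquinone (10 mol%), CH2Cl2, 40 °C
Reagents that add atoms: none
Why: Olefin cross-metathesis of two unhindered terminal alkenes under thermodynamic control, with excess allylbenzene against phosphonate homodimer and benzoquinone against double-bond migration, should give mainly the E allylic phosphonate, which is purified from minor Z isomer.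

**Step 9**
Reactants: 14 methyl 2-[(3S,4R,6R)-4,6-dimethyl-6-(2-oxopropyl)-1,2-dioxan-3-yl]acetate; 17 diethyl [(2E)-4-phenylbut-2-en-1-yl]phosphonate
Product: 19 methyl 2-[(3S,4R,6R)-4,6-dimethyl-6-[(2E,4E)-2-methyl-6-phenylhexa-2,4-dien-1-yl]-1,2-dioxan-3-yl]acetate (target), via lithiated phosphonate 18 (not isolated)
Conditions: 17 (1.5 equiv), n-BuLi (1.0 equiv per 17), THF, −78 °C; then 14, DMPU, −78 °C to rt
Reagents that add atoms: none
Why: In this Horner–Wadsworth–Emmons olefination the lithiated allylic phosphonate, formed with no excess base, should add through its α-carbon to the methyl ketone at low temperature and lose lithium diethyl phosphate on warming to give the conjugated diene, with the neopentyl-like C1' methylene taking the position anti to the diene chain (2'E), the 4'E geometry carried over from 17, and the dialkyl peroxide tolerating the phosphonate carbanion.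

**Compound list**

1 | methyl (2R)-3-hydroxy-2-methylpropanoate | COC(=O)[C@H](C)CO | starting material
2 | methyl (2S)-3-iodo-2-methylpropanoate | COC(=O)[C@H](C)CI | intermediate
3 | pentane-2,4-dione | CC(=O)CC(C)=O | starting material
4 | (3E)-4-iodopent-3-en-2-one | CC(=O)/C=C(\C)I | intermediate
5 | [(2S)-3-methoxy-2-methyl-3-oxopropyl]zinc iodide | COC(=O)[C@H](C)C[Zn]I | intermediate (not isolated)
6 | methyl (2R,4E)-2,4-dimethyl-6-oxohept-4-enoate | COC(=O)[C@H](C)C/C(C)=C/C(C)=O | intermediate
7 | (2R,4E)-2,4-dimethylhept-4-ene-1,6-diol (C6 epimers) | OC[C@H](C)C/C(C)=C/C(C)O | intermediate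
8 | (2R,4E)-2,4-dimethyl-6-oxohept-4-enal | O=C[C@H](C)C/C(C)=C/C(C)=O | intermediate
9 | methyl 2-(triphenyl-λ5-phosphanylidene)acetate | COC(=O)C=P(c1ccccc1)(c1ccccc1)c1ccccc1 | starting material
10 | methyl (2E,4R,6E)-4,6-dimethyl-8-oxonona-2,6-dienoate | COC(=O)/C=C/[C@H](C)C/C(C)=C/C(C)=O | intermediate
11 | hydrogen peroxide | OO | starting material
12 | methyl (2E,4R,6R)-6-hydroperoxy-4,6-dimethyl-8-oxonon-2-enoate | COC(=O)/C=C/[C@H](C)C[C@@](C)(OO)CC(C)=O | intermediate (not isolated)
13 | methyl (2E,4R)-5-[(3R)-5-hydroxy-3,5-dimethyl-1,2-dioxolan-3-yl]-4-methylpent-2-enoate (hemiketal epimers) | COC(=O)/C=C/[C@H](C)C[C@]1(C)CC(C)(O)OO1 | intermediate (not isolated)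
14 | methyl 2-[(3S,4R,6R)-4,6-dimethyl-6-(2-oxopropyl)-1,2-dioxan-3-yl]acetate | COC(=O)C[C@@H]1OO[C@@](C)(CC(C)=O)C[C@H]1C | intermediate
15 | allylbenzene (prop-2-en-1-ylbenzene) | C=CCc1ccccc1 | starting material
16 | diethyl allylphosphonate | C=CCP(=O)(OCC)OCC | starting material
17 | diethyl [(2E)-4-phenylbut-2-en-1-yl]phosphonate | CCOP(=O)(C/C=C/Cc1ccccc1)OCC | intermediate
18 | diethyl [(2E)-1-lithio-4-phenylbut-2-en-1-yl]phosphonate | [Li]C(/C=C/Cc1ccccc1)P(=O)(OCC)OCC | intermediate (not isolated)
19 | methyl 2-[(3S,4R,6R)-4,6-dimethyl-6-[(2E,4E)-2-methyl-6-phenylhexa-2,4-dien-1-yl]-1,2-dioxan-3-yl]acetate | COC(=O)C[C@@H]1OO[C@@](C)(C/C(C)=C/C=C/Cc2ccccc2)C[C@H]1C | target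

**Step count and risks**

Total step count: 9. Longest linear sequence: 7 steps (steps 1, 3, 4, 5, 6, 7, 9); steps 2 and 8 are one-step side branches.

Steps most likely to fail:

1. Step 7 (proposed new method). The hindered β,β-disubstituted iminium ion may take up H2O2 slowly and with poor facial discrimination, also through E/Z scrambling of the enone via the dienamine. The β-peroxy enamine or enolate may collapse to the epoxy ketone, and the ring closure may give some 3,4-cis material. The fallback uses known reaction types only, sets out from diol 7 and returns at 14. Diol 7 is subjected to cobalt-catalysed Mukaiyama–Isayama hydroperoxysilylation (Co(thd)2, thd = 2,2,6,6-tetramethylheptane-3,5-dionate, O2, Et3SiH, 1,2-dichloroethane, rt). Hydrogen-atom transfer to C5 and O2 capture at the tertiary C4 radical should give (2R)-2,4-dimethyl-4-[(triethylsilyl)peroxy]heptane-1,6-diol F1 as a mixture at the peroxide carbon. Dess–Martin oxidation should give (2R)-2,4-dimethyl-6-oxo-4-[(triethylsilyl)peroxy]heptanal F2, and Wittig reaction with 9 should give methyl (2E,4R)-4,6-dimethyl-8-oxo-6-[(triethylsilyl)peroxy]non-2-enoate F3. Bu4NF buffered with AcOH in THF removes the silyl group to give hydroperoxide 12 together with its C6 epimer methyl (2E,4R,6S)-6-hydroperoxy-4,6-dimethyl-8-oxonon-2-enoate F4. Et3N in CF3CH2OH then closes both by the established 6-exo peroxy-Michael addition to 14 and its C6 epimer methyl 2-[(3S,4R,6S)-4,6-dimethyl-6-(2-oxopropyl)-1,2-dioxan-3-yl]acetate F5, which are separated by chromatography. This gives up control of C6 and costs the material that ends up as F5.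

2. Step 9. The phosphonate carbanion may enolise the methyl ketone, leading to E1cB opening of the β-peroxy ketone. Reversible α-addition may drift towards γ-adducts, and E-selectivity at the new trisubstituted alkene may be incomplete. The fallback forms C3'–C4' by cross-coupling instead; it sets out from 14 and arrives at 19. Bis[(pinacolato)boryl]methane is deprotonated with lithium 2,2,6,6-tetramethylpiperidide (THF, 0 °C) and added to 14 at −78 °C. This boron-Wittig olefination should place boron anti to the larger C1' substituent and give methyl 2-[(3S,4R,6R)-4,6-dimethyl-6-[(2E)-2-methyl-3-(4,4,5,5-tetramethyl-1,3,2-dioxaborolan-2-yl)prop-2-en-1-yl]-1,2-dioxan-3-yl]acetate F6, whose geometric purity can be secured by chromatography. Its partner [(2E)-3-iodoprop-2-en-1-yl]benzene F7 is made from prop-2-yn-1-ylbenzene by syn-hydrozirconation with Cp2Zr(H)Cl and iodinolysis. Suzuki–Miyaura coupling of F6 with F7 (PdCl2(dppf), aq. K3PO4, THF, rt) should give 19 with both alkene geometries retained.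

3. Step 3, together with its partner from step 2. The β-iodo enone may form mainly as the Z isomer or lose its geometry at the vinylpalladium stage, giving Z-contaminated enone; part of the zinc reagent may also be lost by protonation. The fallback fixes the geometry by syn-hydrometallation; it sets out from alkylzinc iodide 5 and returns at diol 7. Pent-3-yn-2-ol is silylated (t-BuMe2SiCl, imidazole) to tert-butyldimethyl(pent-3-yn-2-yloxy)silane F8. Hydrozirconation with Cp2Zr(H)Cl (THF, 50 °C, zirconium at the methyl-bearing carbon) and iodinolysis should give tert-butyl{[(3E)-4-iodopent-3-en-2-yl]oxy}dimethylsilane F9. Negishi coupling of 5 with F9 (Pd(PPh3)4, THF) should give methyl (2R,4E)-6-[(tert-butyldimethylsilyl)oxy]-2,4-dimethylhept-4-enoate F10. Reduction with iBu2AlH gives (2R,4E)-6-[(tert-butyldimethylsilyl)oxy]-2,4-dimethylhept-4-en-1-ol F11, and Bu4NF then gives diol 7.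

**Further compounds**

F1 | step 7 | (2R)-2,4-dimethyl-4-[(triethylsilyl)peroxy]heptane-1,6-diol | OC[C@H](C)CC(C)(OO[Si](CC)(CC)CC)CC(C)O
F2 | step 7 | (2R)-2,4-dimethyl-6-oxo-4-[(triethylsilyl)peroxy]heptanal | O=C[C@H](C)CC(C)(OO[Si](CC)(CC)CC)CC(C)=O
F3 | step 7 | methyl (2E,4R)-4,6-dimethyl-8-oxo-6-[(triethylsilyl)peroxy]non-2-enoate | COC(=O)/C=C/[C@H](C)CC(C)(OO[Si](CC)(CC)CC)CC(C)=O
F4 | step 7 | methyl (2E,4R,6S)-6-hydroperoxy-4,6-dimethyl-8-oxonon-2-enoate | COC(=O)/C=C/[C@H](C)C[C@](C)(OO)CC(C)=O
F5 | step 7 | methyl 2-[(3S,4R,6S)-4,6-dimethyl-6-(2-oxopropyl)-1,2-dioxan-3-yl]acetate | COC(=O)C[C@@H]1OO[C@](C)(CC(C)=O)C[C@H]1C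
F6 | step 9 | methyl 2-[(3S,4R,6R)-4,6-dimethyl-6-[(2E)-2-methyl-3-(4,4,5,5-tetramethyl-1,3,2-dioxaborolan-2-yl)prop-2-en-1-yl]-1,2-dioxan-3-yl]acetate | COC(=O)C[C@@H]1OO[C@@](C)(C/C(C)=C/B2OC(C)(C)C(C)(C)O2)C[C@H]1C
F7 | step 9 | [(2E)-3-iodoprop-2-en-1-yl]benzene | I/C=C/Cc1ccccc1
F8 | step 3 | tert-butyldimethyl(pent-3-yn-2-yloxy)silane | CC#CC(C)O[Si](C)(C)C(C)(C)C
F9 | step 3 | tert-butyl{[(3E)-4-iodopent-3-en-2-yl]oxy}dimethylsilane | I/C(C)=C/C(C)O[Si](C)(C)C(C)(C)C
F10 | step 3 | methyl (2R,4E)-6-[(tert-butyldimethylsilyl)oxy]-2,4-dimethylhept-4-enoate | COC(=O)[C@H](C)C/C(C)=C/C(C)O[Si](C)(C)C(C)(C)C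
F11 | step 3 | (2R,4E)-6-[(tert-butyldimethylsilyl)oxy]-2,4-dimethylhept-4-en-1-ol | OC[C@H](C)C/C(C)=C/C(C)O[Si](C)(C)C(C)(C)C
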